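**Retrosynthetic overview**
- Ring C is opened at O1–C2. The flavone comes from a 2'-hydroxychalcone by iodine/DMSO oxidative oxa-cyclisation.
- The 2'-oxygen (future O1, bond C8a–O1) is removed next. It is installed by a ketone-directed C–H oxygenation of the chalcone. Ring A is a 3,4,5-trimethoxyphenyl ketone with two equivalent ortho C–H sites, so only the 6,7,8-trimethoxy pattern can result.
- The chalcone is cut at Cα=Cβ into 3',4',5'-trimethoxyacetophenone and 3-hydroxy-4,5-dimethoxybenzaldehyde (Claisen–Schmidt).
- Ring order: rings A and B are bought intact, and ring C is the only ring formed and is closed last. Oxygenation precedes ring closure because the C4 carbonyl of a finished flavone would steer the same chemistry to C5–H.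
- There are no protecting-group steps. The ring-B phenol masks itself as a trifluoroacetate in the oxygenation medium and is freed on aqueous work-up.

Assumption: the target SMILES has no stereocentre and no stereogenic double bond, so the compound is achiral and no enantiocontrol is needed. Both starting materials are taken as catalogue chemicals.

**Step 1**
Reactants: 1 3',4',5'-trimethoxyacetophenone; 2 3-hydroxy-4,5-dimethoxybenzaldehyde
Product: 3 (E)-3-(3-hydroxy-4,5-dimethoxyphenyl)-1-(3,4,5-trimethoxyphenyl)prop-2-en-1-one
Conditions: KOH (3 equiv), EtOH, N2, rt, 24 h; then dilute aq HCl to pH 3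
Reagents that add atoms: none
Why: Claisen–Schmidt condensation in which only 1 can enolise and only 2 is an aldehyde, the meta-phenoxide of 2 is not conjugated with the CHO group so the aldehyde stays electrophilic, and E1cB dehydration gives the thermodynamically favoured (E)-enone without forming a stereocentre.

**Step 2**
Reactants: 3 (E)-3-(3-hydroxy-4,5-dimethoxyphenyl)-1-(3,4,5-trimethoxyphenyl)prop-2-en-1-one
Product: 6 (E)-1-(2-hydroxy-3,4,5-trimethoxyphenyl)-3-(3-hydroxy-4,5-dimethoxyphenyl)prop-2-en-1-one, via ring-B trifluoroacetate 4 (not isolated), via bis(trifluoroacetate) 5 (not isolated)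
Conditions: Pd(O2CCF3)2 (10 mol %), K2S2O8 (1.2 equiv), CF3CO2H/(CF3CO)2O 9:1, 40 °C, 12 h; evaporate; THF/H2O 1:1, rt, 1 h
Reagents that add atoms: trifluoroacetic acid, OC(=O)C(F)(F)F (its oxygen becomes the 2'-OH of 6); trifluoroacetic anhydride, O=C(OC(=O)C(F)(F)F)C(F)(F)F (CF3CO group of 4 and 5 only, nothing left in 6)
Why: Proposed new method: a ketone-directed ortho-C–H oxygenation carried out on a chalcone-type enone that bears a free phenol, in which (CF3CO)2O first turns the ring-B phenol into the electron-poor ester 4 (self-masking of the most oxidisable site), the enone carbonyl oxygen then binds electrophilic divalent palladium and guides concerted metalation–deprotonation to C2' of ring A (identical with C6' by symmetry and activated by one ortho and one para OMe) to give a five-membered palladacycle, K2S2O8 raises it to tetravalent palladium, C–O reductive elimination with a trifluoroacetate ligand forms the future C8a–O1 bond in 5 (deactivated against a second oxygenation), and water cleaves both labile aryl trifluoroacetates to 6; the closest known reaction type is the palladium- or ruthenium-catalysed ortho-hydroxylation of saturated alkyl aryl ketones and benzophenones in CF3CO2H/(CF3CO)2O, which has not been shown on chalcones carrying a free phenol; no stereocentre is formed and the (E)-alkene is untouched.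

**Step 3**
Reactants: 6 (E)-1-(2-hydroxy-3,4,5-trimethoxyphenyl)-3-(3-hydroxy-4,5-dimethoxyphenyl)prop-2-en-1-one
Product: 8 2-(3-hydroxy-4,5-dimethoxyphenyl)-6,7,8-trimethoxy-4H-chromen-4-one (3'-hydroxy-4',5',6,7,8-pentamethoxyflavone), via racemic flavanone 7 (not isolated)
Conditions: I2 (10 mol %), DMSO, 120 °C, 3 h; aq Na2S2O3 wash
Reagents that add atoms: none
Why: Iodine/DMSO oxidative cyclisation of a 2'-hydroxychalcone, in which hot I2/HI equilibrates 6 with flavanone 7 by 6-endo oxa-Michael addition (O1–C2 bond, ring C closed), iodine-mediated α-iodination and loss of HI give the pyranone while DMSO re-oxidises HI to I2, the transient C2 stereocentre of 7 is erased, and a free 3'-hydroxy-4'-methoxy ring B is known to survive such iodine dehydrogenations (hesperidin to diosmin).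

**Compound list**
1 | 1-(3,4,5-trimethoxyphenyl)ethan-1-one (3',4',5'-trimethoxyacetophenone) | CC(=O)c1cc(OC)c(OC)c(OC)c1 | starting material
2 | 3-hydroxy-4,5-dimethoxybenzaldehyde | O=Cc1cc(O)c(OC)c(OC)c1 | starting material
3 | (E)-3-(3-hydroxy-4,5-dimethoxyphenyl)-1-(3,4,5-trimethoxyphenyl)prop-2-en-1-one | COc1cc(cc(OC)c1OC)C(=O)/C=C/c1cc(O)c(OC)c(OC)c1 | intermediate
4 | 2,3-dimethoxy-5-[(E)-3-oxo-3-(3,4,5-trimethoxyphenyl)prop-1-en-1-yl]phenyl trifluoroacetate | COc1cc(cc(OC)c1OC)C(=O)/C=C/c1cc(OC(=O)C(F)(F)F)c(OC)c(OC)c1 | intermediate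
5 | 2,3-dimethoxy-5-[(E)-3-oxo-3-{3,4,5-trimethoxy-2-[(trifluoroacetyl)oxy]phenyl}prop-1-en-1-yl]phenyl trifluoroacetate | COc1cc(C(=O)/C=C/c2cc(OC(=O)C(F)(F)F)c(OC)c(OC)c2)c(OC(=O)C(F)(F)F)c(OC)c1OC | intermediate
6 | (E)-1-(2-hydroxy-3,4,5-trimethoxyphenyl)-3-(3-hydroxy-4,5-dimethoxyphenyl)prop-2-en-1-one | COc1cc(C(=O)/C=C/c2cc(O)c(OC)c(OC)c2)c(O)c(OC)c1OC | intermediate
7 | racemic 2-(3-hydroxy-4,5-dimethoxyphenyl)-6,7,8-trimethoxychroman-4-one | COc1cc(C2CC(=O)c3cc(OC)c(OC)c(OC)c3O2)cc(O)c1OC | intermediate
8 | 2-(3-hydroxy-4,5-dimethoxyphenyl)-6,7,8-trimethoxy-4H-chromen-4-one (achiral) | COc1cc(-c2cc(=O)c3cc(OC)c(OC)c(OC)c3o2)cc(O)c1OC | target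

**Total step count:** 3. **Longest linear sequence:** 3 steps (1 → 3 → 6 → 8).

**Steps most likely to fail**

**Step 2 (the proposed new step).**
- Palladation at an ortho C–H flanked by OMe may be slow.
- Persulfate may attack the electron-rich rings or the enone.
- The carbonyl could also direct palladation to the cis β-vinyl C–H.
- Heating well above 40 °C in CF3CO2H invites Nazarov-type closure to an indanone.

The fallback uses known chemistry, sets out from 2 and comes back to the route at 6. The ring-A oxygen is bought instead of installed. 2,3,4-Trimethoxyphenol F1 is C-acetylated at its only free ortho position with AcOH/BF3·OEt2 at 90 °C (Fries-type ortho-acylation driven by the boron chelate). This gives 1-(2-hydroxy-3,4,5-trimethoxyphenyl)ethan-1-one F2. F2 is then condensed with 2 (KOH, EtOH, rt, then dilute HCl) in a Claisen–Schmidt reaction that delivers 6 directly.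

**Step 3.**
- Ring B may be iodinated next to the free phenol.
- A competing 5-exo closure would give an aurone.
- The reaction may stall at the flavanone stage.

The fallback sets out from 6 and comes back at 8. It separates ring closure from oxidation and uses no iodine. Compound 6 is isomerised with NaOAc in refluxing EtOH and the flavanone 7 is isolated. Compound 7 is then dehydrogenated with Pd(O2CCF3)2 (10 mol %) in DMSO under O2 (1 atm) at 100 °C, a known aerobic α,β-dehydrogenation through a palladium enolate and β-hydride elimination. No compound outside the list is made (entry F0).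

**Step 1.**
- The phenoxide of 2 lowers the aldehyde reactivity and is air-sensitive.
- The enolate of 1 can add to 3 in a Michael reaction.

The fallback sets out from 1 and comes back at 3. It replaces the basic aldol by a neutral Wittig olefination. Compound 1 is α-brominated with CuBr2 in refluxing EtOAc/CHCl3 to 2-bromo-1-(3,4,5-trimethoxyphenyl)ethan-1-one F3. PPh3 in toluene converts F3 into [2-oxo-2-(3,4,5-trimethoxyphenyl)ethyl]triphenylphosphonium bromide F4. Aqueous NaOH then gives the stabilised ylide 1-(3,4,5-trimethoxyphenyl)-2-(triphenyl-λ5-phosphanylidene)ethan-1-one F5. F5 is too weakly basic to be quenched by the phenol, and with 2 in refluxing toluene it gives (E)-3.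

**Further compounds**
F1 | step 2 | 2,3,4-trimethoxyphenol (bought) | COc1ccc(O)c(OC)c1OC
F2 | step 2 | 1-(2-hydroxy-3,4,5-trimethoxyphenyl)ethan-1-one | CC(=O)c1cc(OC)c(OC)c(OC)c1O
F0 | step 3 | none | none
F3 | step 1 | 2-bromo-1-(3,4,5-trimethoxyphenyl)ethan-1-one | COc1cc(cc(OC)c1OC)C(=O)CBr
F4 | step 1 | [2-oxo-2-(3,4,5-trimethoxyphenyl)ethyl]triphenylphosphonium bromide | COc1cc(cc(OC)c1OC)C(=O)C[P+](c1ccccc1)(c1ccccc1)c1ccccc1.[Br-]
F5 | step 1 | 1-(3,4,5-trimethoxyphenyl)-2-(triphenyl-λ5-phosphanylidene)ethan-1-one | COc1cc(cc(OC)c1OC)C(=O)C=P(c1ccccc1)(c1ccccc1)c1ccccc1
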